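**Retrosynthetic overview**
1. The target comes from reductive removal of a sulfonyl group on the CH2 between ketone and alkene; the 14-membered ring is closed just before by an intramolecular B-alkyl Suzuki–Miyaura coupling (terminal vinyl + E-vinyl iodide), which fixes the E-alkene.
2. The β-keto sulfone comes from opening a cis-fused bis-γ-lactone with a lithiated allyl sulfone; the temporary second lactone (ring B) fixes the ring-fusion carbon next to the future ketone.
3. The butanolide (ring A) comes from a chelation-controlled Mukaiyama aldol/lactonisation of an α-PMB-oxy aldehyde with a ketene thioacetal made from (S)-citramalic acid, which supplies the tertiary carbinol.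
4. The 2,5-trans oxolane comes from Sharpless epoxidation of a (Z)-allylic alcohol with 5-exo epoxide opening by a hydroxyl set in a syn-crotylboration of a neryl acetate-derived aldehyde.
5. Ring order: oxolane, then butanolide ring A, then temporary lactone ring B (opened again), then the 14-membered carbocycle.

Assumption: neryl acetate, (S)-citramalic acid and (2E)-3-iodo-2-methylprop-2-en-1-ol are bought, and (Z)-crotyl-B(Ipc)2 is used as a freshly prepared reagent solution.

This route has not been run; selectivities are argued from known reaction types.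

**Route**

Step 1
Reactants: 1 neryl acetate
Product: 2 (2Z)-3-methyl-6-oxohex-2-en-1-yl acetate
Conditions: O3 (1.0 equiv), CH2Cl2/pyridine, −78 °C; then Me2S, −78 °C → rt
Reagents that add atoms: ozone, [O-][O+]=O
Why: Chemoselective ozonolysis, in which the electron-rich isopropylidene alkene reacts faster than the alkene deactivated by the allylic acetate; no stereocentre is formed.

Step 2
Reactants: 2 (2Z)-3-methyl-6-oxohex-2-en-1-yl acetate
Product: 4 (2Z,6R,7R)-3,7-dimethylnona-2,8-diene-1,6-diol, via hydroxy acetate 3 (not isolated)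
Conditions: (Z)-crotyl-B(Ipc)2 [Ipc from (+)-α-pinene], THF/Et2O, −78 °C; then NaOH, H2O2, MeOH/H2O, 0 °C → rt
Reagents that add atoms: (Z)-crotyl-B(Ipc)2, C/C=C\CB([C@@H]1C[C@@H]2C[C@H]([C@H]1C)C2(C)C)[C@@H]1C[C@@H]2C[C@H]([C@H]1C)C2(C)C
Why: Brown crotylboration through a closed chair transition state, where the (Z)-crotyl unit gives the syn methyl/hydroxyl pair and the Ipc ligands direct Si-face attack to set both centres as R,R; the alkaline peroxide work-up also saponifies the primary acetate.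

Step 3
Reactants: 4 (2Z,6R,7R)-3,7-dimethylnona-2,8-diene-1,6-diol
Product: 6 (1R)-1-[(2R,5R)-5-[(2R)-but-3-en-2-yl]-2-methyloxolan-2-yl]ethane-1,2-diol, via epoxy diol 5 (not isolated)
Conditions: Ti(OiPr)4 (10 mol %), D-(−)-diethyl tartrate (12 mol %), t-BuOOH, 4 Å MS, CH2Cl2, −25 °C; then CSA (cat.), 0 °C
Reagents that add atoms: tert-butyl hydroperoxide, CC(C)(C)OO
Why: Sharpless asymmetric epoxidation under reagent control (D-tartrate on the Z-allylic alcohol gives the 2R,3S-epoxide) followed by acid-promoted 5-exo-tet opening at the tertiary epoxide carbon by the secondary hydroxyl with inversion, which sets the quaternary ether carbon, the adjacent carbinol and the 2,5-trans relation of the two chain carbons on the oxolane.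

Step 4
Reactants: 6 (1R)-1-[(2R,5R)-5-[(2R)-but-3-en-2-yl]-2-methyloxolan-2-yl]ethane-1,2-diol
Product: 7 (4R)-4-[(2R,5R)-5-[(2R)-but-3-en-2-yl]-2-methyloxolan-2-yl]-2-(4-methoxyphenyl)-1,3-dioxolane (both acetal epimers)
Conditions: 4-MeOC6H4CH(OMe)2, CSA (cat.), CH2Cl2, rt
Reagents that add atoms: 4-methoxybenzaldehyde dimethyl acetal, COc1ccc(C(OC)OC)cc1
Why: Acid-catalysed transacetalisation of the 1,2-diol to the five-membered p-methoxybenzylidene acetal; no chain stereocentre is touched.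

Step 5
Reactants: 7 (4R)-4-[(2R,5R)-5-[(2R)-but-3-en-2-yl]-2-methyloxolan-2-yl]-2-(4-methoxyphenyl)-1,3-dioxolane
Product: 8 (2R)-2-[(2R,5R)-5-[(2R)-but-3-en-2-yl]-2-methyloxolan-2-yl]-2-[(4-methoxybenzyl)oxy]ethan-1-ol
Conditions: iBu2AlH (3 equiv), CH2Cl2, −78 → 0 °C
Reagents that add atoms: none
Why: Regioselective reductive acetal opening, in which aluminium binds the less hindered primary oxygen so that hydride delivery leaves the PMB ether on the hindered secondary oxygen.

Step 6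
Reactants: 8 (2R)-2-[(2R,5R)-5-[(2R)-but-3-en-2-yl]-2-methyloxolan-2-yl]-2-[(4-methoxybenzyl)oxy]ethan-1-ol
Product: 9 (2S)-2-[(2R,5R)-5-[(2R)-but-3-en-2-yl]-2-methyloxolan-2-yl]-2-[(4-methoxybenzyl)oxy]acetaldehyde
Conditions: Dess–Martin periodinane, pyridine, CH2Cl2, 0 °C → rt; used at once
Reagents that add atoms: none
Why: Dess–Martin oxidation under buffered conditions gives the α-alkoxy aldehyde without epimerisation (the descriptor changes only through CIP priorities).

Step 7
Reactants: 10 (S)-citramalic acid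
Product: 11 2-[(4S)-2,2,4-trimethyl-5-oxo-1,3-dioxolan-4-yl]acetic acid
Conditions: Me2C(OMe)2, TsOH (cat.), rt
Reagents that add atoms: 2,2-dimethoxypropane, COC(C)(C)OC
Why: Acid-catalysed acetonide formation ties up the α-hydroxy acid as the five-membered dioxolanone and leaves the CH2CO2H arm free; the chiral-pool centre is untouched.

Step 8
Reactants: 11 2-[(4S)-2,2,4-trimethyl-5-oxo-1,3-dioxolan-4-yl]acetic acid
Product: 12 S-ethyl 2-[(4S)-2,2,4-trimethyl-5-oxo-1,3-dioxolan-4-yl]ethanethioate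
Conditions: EtSH, EDC, DMAP (cat.), CH2Cl2, 0 °C → rt
Reagents that add atoms: ethanethiol, CCS
Why: Carbodiimide (Steglich-type) thioesterification of the free acid; no stereocentre is involved.

Step 9
Reactants: 12 S-ethyl 2-[(4S)-2,2,4-trimethyl-5-oxo-1,3-dioxolan-4-yl]ethanethioate
Product: 13 (5S)-5-[2-(ethylsulfanyl)-2-(trimethylsilyloxy)ethenyl]-2,2,5-trimethyl-1,3-dioxolan-4-one (E/Z mixture)
Conditions: LiN(iPr)2, Me3SiCl (internal quench), THF, −78 °C; used crude
Reagents that add atoms: chlorotrimethylsilane, C[Si](C)(C)Cl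
Why: Kinetic enolisation and O-silylation at the only enolisable position (CH2 next to the thioester), with the internal quench outrunning β-elimination.

Step 10
Reactants: 9 (2S)-2-[(2R,5R)-5-[(2R)-but-3-en-2-yl]-2-methyloxolan-2-yl]-2-[(4-methoxybenzyl)oxy]acetaldehyde; 13 (5S)-5-[2-(ethylsulfanyl)-2-(trimethylsilyloxy)ethenyl]-2,2,5-trimethyl-1,3-dioxolan-4-one
Product: 15 S-ethyl (2S,4S)-2-{(R)-[(2R,5R)-5-[(2R)-but-3-en-2-yl]-2-methyloxolan-2-yl][(4-methoxybenzyl)oxy]methyl}-4-hydroxy-4-methyl-5-oxooxolane-3-carbothioate (C-3 epimers), via aldol adduct 14 (not isolated)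
Conditions: MgBr2·OEt2 (3 equiv), CH2Cl2, −78 → −20 °C; aq. NH4Cl; then CSA (cat.), CH2Cl2, rt
Reagents that add atoms: none
Why: Mukaiyama aldol addition to the Cram chelate (Mg bridging C=O and the α-OPMB oxygen) puts the nucleophile on the α-hydrogen face and gives the syn 1,2-dioxygen pattern (new carbinol S), after which the new hydroxyl lactonises onto the dioxolanone with loss of acetone; the CH next to the thioester stays a mixture.

Step 11
Reactants: 15 S-ethyl (2S,4S)-2-{(R)-[(2R,5R)-5-[(2R)-but-3-en-2-yl]-2-methyloxolan-2-yl][(4-methoxybenzyl)oxy]methyl}-4-hydroxy-4-methyl-5-oxooxolane-3-carbothioate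
Product: 17 (3S,3aS,6R,6aS)-6-[(2R,5R)-5-[(2R)-but-3-en-2-yl]-2-methyloxolan-2-yl]-3-hydroxy-3-methyltetrahydrofuro[3,4-b]furan-2,4-dione, via hydroxy thioester 16 (not isolated)
Conditions: DDQ, CH2Cl2/pH 7 buffer, 0 °C; then DBU (0.3 equiv), toluene, rt → 40 °C
Reagents that add atoms: none
Why: Oxidative PMB cleavage followed by base-mediated epimerisation α to the thioester with thermodynamic funnelling, since only the epimer with the thioester cis to the carbinol side chain can lactonise, so the mixture converges on the cis-fused bis-lactone and that centre is fixed as S.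

Step 12
Reactants: 18 (2E)-3-iodo-2-methylprop-2-en-1-ol
Product: 20 [(2E)-3-iodo-2-methylprop-2-en-1-yl]sulfonylbenzene, via allylic mesylate 19 (not isolated)
Conditions: MsCl, Et3N, CH2Cl2, 0 °C; then PhSO2Na, DMF, rt
Reagents that add atoms: sodium benzenesulfinate, [Na+].[O-]S(=O)c1ccccc1
Why: Mesylation then SN2 S-alkylation of the sulfinate gives the allyl sulfone with the E-vinyl iodide unchanged.

Step 13
Reactants: 17 (3S,3aS,6R,6aS)-6-[(2R,5R)-5-[(2R)-but-3-en-2-yl]-2-methyloxolan-2-yl]-3-hydroxy-3-methyltetrahydrofuro[3,4-b]furan-2,4-dione; 20 [(2E)-3-iodo-2-methylprop-2-en-1-yl]sulfonylbenzene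
Product: 21 (3S,4S,5S)-5-{(R)-[(2R,5R)-5-[(2R)-but-3-en-2-yl]-2-methyloxolan-2-yl](hydroxy)methyl}-3-hydroxy-4-[(3E)-4-iodo-3-methyl-2-(phenylsulfonyl)but-3-enoyl]-3-methyloxolan-2-one (epimers at the sulfonyl carbon)
Conditions: 20 (3 equiv), LiN(SiMe3)2 (3.1 equiv), THF, −78 °C; then 17, −78 °C, 1 h; AcOH quench at −78 °C
Reagents that add atoms: none
Why: Claisen-type acylation of the α-sulfonyl allyl anion (α-attack, alkene geometry retained) on the less hindered lactone carbonyl of ring B frees the secondary carbinol, and the product sits as its sulfonyl-stabilised enolate so the adjacent ring-fusion centre is not epimerised.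

Step 14
Reactants: 21 (3S,4S,5S)-5-{(R)-[(2R,5R)-5-[(2R)-but-3-en-2-yl]-2-methyloxolan-2-yl](hydroxy)methyl}-3-hydroxy-4-[(3E)-4-iodo-3-methyl-2-(phenylsulfonyl)but-3-enoyl]-3-methyloxolan-2-one
Product: 23 macrocyclic β-keto sulfone (the target bearing PhSO2 on the ring CH2 between ketone and alkene; epimers at that carbon), via alkylborane 22 (not isolated)
Conditions: 9-BBN dimer (excess), THF, rt; H2O; then slow addition to Pd(dppf)Cl2 (20 mol %), AsPh3, Cs2CO3, DMF/THF/H2O, rt, 2 mM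
Reagents that add atoms: none
Why: Intramolecular B-alkyl Suzuki–Miyaura coupling (anti-Markovnikov hydroboration of the terminal alkene, then coupling with the vinyl iodide with retention) closes the 14-membered ring with the E-trisubstituted alkene; no stereocentre is affected.

Step 15
Reactants: 23 macrocyclic β-keto sulfone
Product: 24 target CNP0264573.3
Conditions: SmI2 (2.5 equiv), THF/MeOH, −78 °C
Reagents that add atoms: none
Why: Single-electron reductive desulfonylation of the β-keto sulfone, with kinetic α-protonation of the samarium dienolate leaving the β,γ-alkene in place; the cold, non-basic conditions avoid retro-aldol cleavage and epimerisation.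

**Compound list**

1 | neryl acetate, (2Z)-3,7-dimethylocta-2,6-dien-1-yl acetate | CC(=O)OC/C=C(C)\CCC=C(C)C | starting material
2 | (2Z)-3-methyl-6-oxohex-2-en-1-yl acetate | CC(=O)OC/C=C(C)\CCC=O | intermediate
3 | (2Z,6R,7R)-6-hydroxy-3,7-dimethylnona-2,8-dien-1-yl acetate (not isolated) | C=C[C@@H](C)[C@H](O)CC/C(C)=C\COC(C)=O | intermediate
4 | (2Z,6R,7R)-3,7-dimethylnona-2,8-diene-1,6-diol | C=C[C@@H](C)[C@H](O)CC/C(C)=C\CO | intermediate
5 | [(2R,3S)-3-[(3R,4R)-3-hydroxy-4-methylhex-5-en-1-yl]-3-methyloxiran-2-yl]methanol (not isolated) | C=C[C@@H](C)[C@H](O)CC[C@]1(C)O[C@@H]1CO | intermediate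
6 | (1R)-1-[(2R,5R)-5-[(2R)-but-3-en-2-yl]-2-methyloxolan-2-yl]ethane-1,2-diol | C=C[C@@H](C)[C@H]1CC[C@@](C)(O1)[C@H](O)CO | intermediate
7 | (4R)-4-[(2R,5R)-5-[(2R)-but-3-en-2-yl]-2-methyloxolan-2-yl]-2-(4-methoxyphenyl)-1,3-dioxolane (acetal epimers) | C=C[C@@H](C)[C@H]1CC[C@@](C)(O1)[C@H]1COC(c2ccc(OC)cc2)O1 | intermediate
8 | (2R)-2-[(2R,5R)-5-[(2R)-but-3-en-2-yl]-2-methyloxolan-2-yl]-2-[(4-methoxybenzyl)oxy]ethan-1-ol | C=C[C@@H](C)[C@H]1CC[C@@](C)(O1)[C@H](OCc1ccc(OC)cc1)CO | intermediate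
9 | (2S)-2-[(2R,5R)-5-[(2R)-but-3-en-2-yl]-2-methyloxolan-2-yl]-2-[(4-methoxybenzyl)oxy]acetaldehyde | C=C[C@@H](C)[C@H]1CC[C@@](C)(O1)[C@H](OCc1ccc(OC)cc1)C=O | intermediate
10 | (S)-citramalic acid, (2S)-2-hydroxy-2-methylbutanedioic acid | C[C@](O)(CC(=O)O)C(=O)O | starting material
11 | 2-[(4S)-2,2,4-trimethyl-5-oxo-1,3-dioxolan-4-yl]acetic acid | C[C@@]1(CC(=O)O)OC(C)(C)OC1=O | intermediate
12 | S-ethyl 2-[(4S)-2,2,4-trimethyl-5-oxo-1,3-dioxolan-4-yl]ethanethioate | CCSC(=O)C[C@]1(C)OC(C)(C)OC1=O | intermediate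
13 | (5S)-5-[2-(ethylsulfanyl)-2-(trimethylsilyloxy)ethenyl]-2,2,5-trimethyl-1,3-dioxolan-4-one (E/Z mixture) | CCSC(O[Si](C)(C)C)=C[C@]1(C)OC(C)(C)OC1=O | intermediate
14 | S-ethyl (3S,4R)-4-[(2R,5R)-5-[(2R)-but-3-en-2-yl]-2-methyloxolan-2-yl]-3-hydroxy-4-[(4-methoxybenzyl)oxy]-2-[(4S)-2,2,4-trimethyl-5-oxo-1,3-dioxolan-4-yl]butanethioate (C-2 epimers; not isolated) | C=C[C@@H](C)[C@H]1CC[C@@](C)(O1)[C@H](OCc1ccc(OC)cc1)[C@@H](O)C(C(=O)SCC)[C@]1(C)OC(C)(C)OC1=O | intermediate
15 | S-ethyl (2S,4S)-2-{(R)-[(2R,5R)-5-[(2R)-but-3-en-2-yl]-2-methyloxolan-2-yl][(4-methoxybenzyl)oxy]methyl}-4-hydroxy-4-methyl-5-oxooxolane-3-carbothioate (C-3 epimers) | C=C[C@@H](C)[C@H]1CC[C@@](C)(O1)[C@H](OCc1ccc(OC)cc1)[C@H]1OC(=O)[C@@](C)(O)C1C(=O)SCC | intermediate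
16 | S-ethyl (2S,4S)-2-{(R)-[(2R,5R)-5-[(2R)-but-3-en-2-yl]-2-methyloxolan-2-yl](hydroxy)methyl}-4-hydroxy-4-methyl-5-oxooxolane-3-carbothioate (C-3 epimers; not isolated) | C=C[C@@H](C)[C@H]1CC[C@@](C)(O1)[C@H](O)[C@H]1OC(=O)[C@@](C)(O)C1C(=O)SCC | intermediate
17 | (3S,3aS,6R,6aS)-6-[(2R,5R)-5-[(2R)-but-3-en-2-yl]-2-methyloxolan-2-yl]-3-hydroxy-3-methyltetrahydrofuro[3,4-b]furan-2,4-dione (cis-fused bis-γ-lactone) | C=C[C@@H](C)[C@H]1CC[C@@](C)(O1)[C@@H]1OC(=O)[C@H]2[C@@H]1OC(=O)[C@@]2(C)O | intermediate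
18 | (2E)-3-iodo-2-methylprop-2-en-1-ol | OC/C(C)=C/I | starting material
19 | (2E)-3-iodo-2-methylprop-2-en-1-yl methanesulfonate (not isolated) | CS(=O)(=O)OC/C(C)=C/I | intermediate
20 | [(2E)-3-iodo-2-methylprop-2-en-1-yl]sulfonylbenzene | O=S(=O)(C/C(C)=C/I)c1ccccc1 | intermediate
21 | (3S,4S,5S)-5-{(R)-[(2R,5R)-5-[(2R)-but-3-en-2-yl]-2-methyloxolan-2-yl](hydroxy)methyl}-3-hydroxy-4-[(3E)-4-iodo-3-methyl-2-(phenylsulfonyl)but-3-enoyl]-3-methyloxolan-2-one (epimers at the sulfonyl carbon; may sit as the cyclic hemiketal) | C=C[C@@H](C)[C@H]1CC[C@@](C)(O1)[C@H](O)[C@H]1OC(=O)[C@@](C)(O)[C@H]1C(=O)C(S(=O)(=O)c1ccccc1)/C(C)=C/I | intermediate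
22 | anti-Markovnikov 9-BBN adduct of 21, boron on the former terminal CH2 (not isolated) | C1CCC2CCCC1B2CC[C@@H](C)[C@H]1CC[C@@](C)(O1)[C@H](O)[C@H]1OC(=O)[C@@](C)(O)[C@H]1C(=O)C(S(=O)(=O)c1ccccc1)/C(C)=C/I | intermediate
23 | macrocyclic β-keto sulfone: target carrying a phenylsulfonyl group on the ring CH2 between ketone and alkene (epimers at that carbon) | C/C1=C\CC[C@@H](C)[C@H]2CC[C@@](C)(O2)[C@H](O)[C@H]2OC(=O)[C@@](C)(O)[C@H]2C(=O)C1S(=O)(=O)c1ccccc1 | intermediate
24 | CNP0264573.3, (1S,2S,3R,4R,7R,8R,11E,15S)-4,7-epoxy-3,15-dihydroxy-14-oxocembr-11-en-16,2-olide | C/C1=C\CC[C@@H](C)[C@H]2CC[C@@](C)(O2)[C@H](O)[C@H]2OC(=O)[C@@](C)(O)[C@H]2C(=O)C1 | target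

**Count and risks**

Total step count: 15. Longest linear sequence: 11 steps (steps 1–6, 10, 11, 13, 14, 15 from neryl acetate).

The three steps most likely to fail:

Step 10, the Mukaiyama aldol. It joins two carbons that each sit next to a quaternary centre, and it needs clean α-chelation. The fallback sets out from 9 and builds the tertiary carbinol by an aldol instead of taking it from citramalic acid. The unhindered ketene thioacetal of S-ethyl thioacetate is added under the same MgBr2·OEt2 chelation control to give the β-hydroxy thioester F1. DDQ and then Et3N close the hydroxy lactone F2. Esterification with pyruvic acid (DCC, DMAP) gives the pyruvate ester F3. Soft enolisation of its lactone (TiCl4, iPr2NEt, CH2Cl2, −78 °C) adds the enolate to the tethered keto group; this closure can only give the cis ring fusion and places the methyl group on the convex face, so the route is rejoined at 17.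

Step 11, the epimerising bis-lactonisation. The bulky oxolanyl group is forced onto the concave face of the bicycle, and the base can also trigger retro-aldol or dehydration. The fallback sets out from 16 (both epimers) and skips the bis-lactone. The thioester itself acylates lithiated 20 (THF, −78 °C) to give the β-keto sulfone epimer mixture F4. The ring-fusion carbon is now next to a ketone and is equilibrated under acid (CSA, CH2Cl2) through the enol, the cis epimer being drained as its five-membered cyclic hemiketal with the neighbouring carbinol. This returns to the route at 21.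

Step 14, the macrocyclic Suzuki coupling. Hydroboration has to spare the masked ketone, and the coupling runs with a lactone, free hydroxyls and a sulfonyl enolate present. The fallback sets out from 8 and moves the Suzuki coupling to an early, intermolecular stage. Hydroboration of 8 (9-BBN) and coupling with 20 (Pd(dppf)Cl2, AsPh3, Cs2CO3) give the sulfone alcohol F5. Dess–Martin oxidation gives the aldehyde F6. The aldol/lactonisation of step 10 with 13 gives the thioester lactone F7, and the DDQ/DBU sequence of step 11 gives the bis-lactone sulfone F8. The ring is then closed by intramolecular acylation of the sulfonyl carbanion on the ring B lactone carbonyl (LiN(SiMe3)2, THF, −78 → −20 °C, 1 mM), which comes back to the route at 23.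

**Further compounds**

F1 | step 10 | S-ethyl (3S,4R)-4-[(2R,5R)-5-[(2R)-but-3-en-2-yl]-2-methyloxolan-2-yl]-3-hydroxy-4-[(4-methoxybenzyl)oxy]butanethioate | C=C[C@@H](C)[C@H]1CC[C@@](C)(O1)[C@H](OCc1ccc(OC)cc1)[C@@H](O)CC(=O)SCC
F2 | step 10 | (4S,5R)-5-[(2R,5R)-5-[(2R)-but-3-en-2-yl]-2-methyloxolan-2-yl]-4-hydroxyoxolan-2-one | C=C[C@@H](C)[C@H]1CC[C@@](C)(O1)[C@@H]1OC(=O)C[C@@H]1O
F3 | step 10 | (2R,3S)-2-[(2R,5R)-5-[(2R)-but-3-en-2-yl]-2-methyloxolan-2-yl]-5-oxooxolan-3-yl 2-oxopropanoate | C=C[C@@H](C)[C@H]1CC[C@@](C)(O1)[C@@H]1OC(=O)C[C@@H]1OC(=O)C(C)=O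
F4 | step 11 | β-keto sulfone of 21 as the mixture of epimers at the lactone carbon that carries the acyl group | C=C[C@@H](C)[C@H]1CC[C@@](C)(O1)[C@H](O)[C@H]1OC(=O)[C@@](C)(O)C1C(=O)C(S(=O)(=O)c1ccccc1)/C(C)=C/I
F5 | step 14 | (2R)-2-[(4-methoxybenzyl)oxy]-2-[(2R,5R)-2-methyl-5-[(2R,5E)-6-methyl-7-(phenylsulfonyl)hept-5-en-2-yl]oxolan-2-yl]ethan-1-ol | C/C(CS(=O)(=O)c1ccccc1)=C\CC[C@@H](C)[C@H]1CC[C@@](C)(O1)[C@H](OCc1ccc(OC)cc1)CO
F6 | step 14 | (2S)-2-[(4-methoxybenzyl)oxy]-2-[(2R,5R)-2-methyl-5-[(2R,5E)-6-methyl-7-(phenylsulfonyl)hept-5-en-2-yl]oxolan-2-yl]acetaldehyde | C/C(CS(=O)(=O)c1ccccc1)=C\CC[C@@H](C)[C@H]1CC[C@@](C)(O1)[C@H](OCc1ccc(OC)cc1)C=O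
F7 | step 14 | S-ethyl (2S,4S)-4-hydroxy-2-{(R)-[(4-methoxybenzyl)oxy][(2R,5R)-2-methyl-5-[(2R,5E)-6-methyl-7-(phenylsulfonyl)hept-5-en-2-yl]oxolan-2-yl]methyl}-4-methyl-5-oxooxolane-3-carbothioate (C-3 epimers) | C/C(CS(=O)(=O)c1ccccc1)=C\CC[C@@H](C)[C@H]1CC[C@@](C)(O1)[C@H](OCc1ccc(OC)cc1)[C@H]1OC(=O)[C@@](C)(O)C1C(=O)SCC
F8 | step 14 | (3S,3aS,6R,6aS)-3-hydroxy-3-methyl-6-[(2R,5R)-2-methyl-5-[(2R,5E)-6-methyl-7-(phenylsulfonyl)hept-5-en-2-yl]oxolan-2-yl]tetrahydrofuro[3,4-b]furan-2,4-dione | C/C(CS(=O)(=O)c1ccccc1)=C\CC[C@@H](C)[C@H]1CC[C@@](C)(O1)[C@@H]1OC(=O)[C@H]2[C@@H]1OC(=O)[C@@]2(C)O
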